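## Retrosynthetic overview

1. The C8–CH2 bond is made last, by a blue-light nickel/iridium decarboxylative coupling of an 8-iodoflavanone with a carboxylate unmasked from a hydroxylactone derived from L-malic acid. The side-chain carbinol centre is bought.
2. The 8-iodoflavanone comes from (2S)-5,7-dimethoxyflavanone by C8-selective iodination.
3. Ring C, the only ring that is made, is closed by intramolecular Friedel–Crafts acylation of a (3S)-3-aryloxy-3-phenylpropanoic acid. Rings A and B are bought.
4. The C2–O bond comes from a Mitsunobu inversion of ethyl (3R)-3-hydroxy-3-phenylpropanoate with 3,5-dimethoxyphenol, so C2 is bought.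
5. The lactone comes from the acetonide of L-malic acid and MeMgBr.

Assumption: the SMILES is read as (2S) at C2 of ring C and (2S) in the side chain, and compounds 2 and 8 are taken as catalogue items (8 is the acetonide of natural L-malic acid).

## Route

Step 1
Reactants: 1 3,5-dimethoxyphenol; 2 ethyl (3R)-3-hydroxy-3-phenylpropanoate
Product: 3 ethyl (3S)-3-(3,5-dimethoxyphenoxy)-3-phenylpropanoate
Conditions: PPh3 (1.3 equiv), DIAD (1.3 equiv), 1 (1.2 equiv), toluene, 0 °C → rt, 12 h
Reagents that add atoms: none
Why: Mitsunobu etherification, in which the phenoxide displaces the activated benzylic alcohol by SN2 with clean inversion (3R → 3S); the β-ester disfavours ionisation, so the bought centre becomes C2 of the flavanone.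

Step 2
Reactants: 3 ethyl (3S)-3-(3,5-dimethoxyphenoxy)-3-phenylpropanoate
Product: 4 (3S)-3-(3,5-dimethoxyphenoxy)-3-phenylpropanoic acid
Conditions: LiOH·H2O (2 equiv), THF–H2O 3:1, 0 °C → rt; then 1 M HCl to pH 3
Reagents that add atoms: lithium hydroxide (used as LiOH·H2O), [Li+].[OH-]
Why: Ester saponification by acyl–oxygen cleavage, which does not touch the stereocentre; the low temperature keeps E1cB loss of the phenoxide slow.

Step 3
Reactants: 4 (3S)-3-(3,5-dimethoxyphenoxy)-3-phenylpropanoic acid
Product: 7 (2S)-8-iodo-5,7-dimethoxyflavanone, via mixed trifluoroacetic anhydride 5 (not isolated), via (2S)-5,7-dimethoxyflavanone 6 (not isolated)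
Conditions: TFAA (1.2 equiv), CH2Cl2, 0 °C → rt, 2 h; then NIS (1.05 equiv), MeCN, 0 °C → rt, dark
Reagents that add atoms: N-iodosuccinimide, O=C1CCC(=O)N1I
Why: Intramolecular Friedel–Crafts acylation closes ring C at either of the two equivalent ortho positions of ring A without touching C2, and the trifluoroacetic acid released then activates NIS for electrophilic aromatic iodination at C8, which is less hindered than C6 (flanked by two methoxy groups) and is the usual site in 5,7-dimethoxyflavonoids.

Step 4
Reactants: 8 (4S)-2,2-dimethyl-5-oxo-1,3-dioxolane-4-acetic acid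
Product: 10 (4S)-4-hydroxy-5,5-dimethyloxolan-2-one, via (3S)-3,4-dihydroxy-4-methylpentanoic acid 9 (not isolated)
Conditions: MeMgBr (4.5 equiv), THF, −20 °C → rt; then 2 M HCl (pH 1), rt, 2 h; continuous EtOAc extraction
Reagents that add atoms: methylmagnesium bromide, C[Mg]Br
Why: The acid is masked in the flask as its magnesium carboxylate while double Grignard addition turns the activated dioxolanone carbonyl into the tertiary alcohol (the acetonide carbon leaves as acetone and is consumed); acidification closes the γ-lactone, and the bought carbinol centre keeps its C–O bond and stays (S).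

Step 5
Reactants: 7 (2S)-8-iodo-5,7-dimethoxyflavanone; 10 (4S)-4-hydroxy-5,5-dimethyloxolan-2-one
Product: 12 (2S)-8-[(2S)-2,3-dihydroxy-3-methylbutyl]-5,7-dimethoxyflavanone, via cesium (3S)-3,4-dihydroxy-4-methylpentanoate 11 (not isolated)
Conditions: 10 (2.0 equiv), CsOH·H2O (1.95 equiv), MeOH–H2O, rt, then evaporate to dryness; add 7 (1.0 equiv), [Ir(dF(CF3)ppy)2(dtbbpy)]PF6 (2 mol %), NiBr2·dme (10 mol %), dtbbpy (15 mol %), degassed DMSO, 450 nm LEDs, 25 °C, 24 h (dF(CF3)ppy = cyclometalated 2-(2,4-difluorophenyl)-5-(trifluoromethyl)pyridine; dtbbpy = 4,4'-di-tert-butyl-2,2'-bipyridine; dme = 1,2-dimethoxyethane)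
Reagents that add atoms: none
Why: Proposed new method: a base-free lactone-unmasking decarboxylative arylation. Slightly less than one equivalent of CsOH per lactone opens 10 to the unprotected β,γ-dihydroxy carboxylate 11. The blue-light-excited trivalent iridium photocatalyst oxidises 11, and loss of CO2 gives the primary radical •CH2–CH(OH)–CMe2OH. Zerovalent nickel (dtbbpy) inserts into the C8–I bond of 7 and captures the radical, and the resulting trivalent aryl(alkyl)nickel reductively eliminates the C8–CH2 bond. The reduced iridium complex returns monovalent nickel to the zerovalent state. The carbinol centre sits next to the radical carbon and is not touched, and C2 is safe because the carboxylate is the only base present. The closest known reaction type is the nickel/iridium metallaphotoredox decarboxylative arylation of aliphatic carboxylic acids with aryl halides. New here are the free 1,2-diol primary carboxylate generated in the flask from a lactone, the di-ortho-oxygenated aryl iodide, and the absence of added base.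

## Compound list

1 | 3,5-dimethoxyphenol | COc1cc(O)cc(OC)c1 | starting material
2 | ethyl (3R)-3-hydroxy-3-phenylpropanoate | CCOC(=O)C[C@@H](O)c1ccccc1 | starting material
3 | ethyl (3S)-3-(3,5-dimethoxyphenoxy)-3-phenylpropanoate | CCOC(=O)C[C@H](Oc1cc(OC)cc(OC)c1)c1ccccc1 | intermediate
4 | (3S)-3-(3,5-dimethoxyphenoxy)-3-phenylpropanoic acid | OC(=O)C[C@H](Oc1cc(OC)cc(OC)c1)c1ccccc1 | intermediate
5 | (3S)-3-(3,5-dimethoxyphenoxy)-3-phenylpropanoic trifluoroacetic anhydride | FC(F)(F)C(=O)OC(=O)C[C@H](Oc1cc(OC)cc(OC)c1)c1ccccc1 | intermediate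
6 | (2S)-5,7-dimethoxyflavanone [(2S)-5,7-dimethoxy-2-phenylchroman-4-one] | COc1cc(OC)c2c(c1)O[C@H](c1ccccc1)CC2=O | intermediate
7 | (2S)-8-iodo-5,7-dimethoxyflavanone | COc1cc(OC)c2c(c1I)O[C@H](c1ccccc1)CC2=O | intermediate
8 | (4S)-2,2-dimethyl-5-oxo-1,3-dioxolane-4-acetic acid (acetonide of L-malic acid) | OC(=O)C[C@@H]1OC(C)(C)OC1=O | starting material
9 | (3S)-3,4-dihydroxy-4-methylpentanoic acid | OC(=O)C[C@H](O)C(C)(C)O | intermediate
10 | (4S)-4-hydroxy-5,5-dimethyloxolan-2-one | CC1(C)OC(=O)C[C@@H]1O | intermediate
11 | cesium (3S)-3,4-dihydroxy-4-methylpentanoate | [Cs+].[O-]C(=O)C[C@H](O)C(C)(C)O | intermediate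
12 | (2S)-8-[(2S)-2,3-dihydroxy-3-methylbutyl]-5,7-dimethoxyflavanone | COc1cc(OC)c2c(c1C[C@H](O)C(C)(C)O)O[C@H](c1ccccc1)CC2=O | target

## Step count and risks

Total steps: 5. Longest linear sequence: 4 (steps 1, 2, 3, 5); step 4 is the side branch.

Steps most likely to fail:

**Step 1 (Mitsunobu on a β-hydroxy ester).** The activated alcohol can eliminate to ethyl cinnamate, which lowers the yield. The fallback sets out from 1 and moves the carbonyl away from the carbinol. Mitsunobu coupling of 1 with bought (R)-3-chloro-1-phenylpropan-1-ol (PPh3, DIAD, THF) gives (S)-1-(3-chloro-1-phenylpropoxy)-3,5-dimethoxybenzene F1 with inversion. KOAc and NaI in DMF at 80 °C give (S)-3-(3,5-dimethoxyphenoxy)-3-phenylpropyl acetate F2. K2CO3 in MeOH gives (S)-3-(3,5-dimethoxyphenoxy)-3-phenylpropan-1-ol F3. Oxidation with TEMPO/PhI(OAc)2 in MeCN–H2O then gives acid 4, where the route is rejoined (3 is bypassed).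

**Step 3 (C8 versus C6 iodination in the one-flask sequence).** A C6/C8 mixture or di-iodination would cost material late in the core synthesis. The fallback sets out from 1 and fixes the regiochemistry before ring C exists. NIS in CH2Cl2 at −20 °C gives 2-iodo-3,5-dimethoxyphenol F4, and the para isomer is removed at this cheap stage. Mitsunobu coupling with 2 gives ethyl (3S)-3-(2-iodo-3,5-dimethoxyphenoxy)-3-phenylpropanoate F5. LiOH gives (3S)-3-(2-iodo-3,5-dimethoxyphenoxy)-3-phenylpropanoic acid F6. TFAA in CH2Cl2 can then close ring C only at the single free ortho position, which gives 7 directly, where the route is rejoined.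

**Step 5 (the proposed new coupling).** The risks are poor radical capture at the di-ortho-substituted arylnickel, protodeiodination back to 6, aryl ester formation by C–O coupling, and interference by the free diol. The fallback uses known chemistry: the nickel-catalysed reductive coupling of an aryl halide with a terminal epoxide under iodide co-catalysis, which opens the epoxide at CH2 through the iodohydrin. It sets out from 7, and the epoxide is built from bought methyl (4S)-2,2-dimethyl-1,3-dioxolane-4-carboxylate (the serine-derived glycerate). MeMgBr in THF gives 2-[(4S)-2,2-dimethyl-1,3-dioxolan-4-yl]propan-2-ol F7. Aqueous AcOH gives (2S)-3-methylbutane-1,2,3-triol F8. TsCl in pyridine at 0 °C gives (2S)-2,3-dihydroxy-3-methylbutyl 4-methylbenzenesulfonate F9. K2CO3 in MeOH gives (S)-2-(oxiran-2-yl)propan-2-ol F10. Coupling of 7 with F10 (NiBr2·dme, 2,2'-bipyridine, NaI, Et3N·HCl, Zn, DMPU, rt) gives 12 directly, where the route ends.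

## Further compounds

F1 | step 1 | (S)-1-(3-chloro-1-phenylpropoxy)-3,5-dimethoxybenzene | COc1cc(OC)cc(O[C@H](c2ccccc2)CCCl)c1
F2 | step 1 | (S)-3-(3,5-dimethoxyphenoxy)-3-phenylpropyl acetate | COc1cc(OC)cc(O[C@H](c2ccccc2)CCOC(C)=O)c1
F3 | step 1 | (S)-3-(3,5-dimethoxyphenoxy)-3-phenylpropan-1-ol | COc1cc(OC)cc(O[C@H](c2ccccc2)CCO)c1
F4 | step 3 | 2-iodo-3,5-dimethoxyphenol | COc1cc(O)c(I)c(OC)c1
F5 | step 3 | ethyl (3S)-3-(2-iodo-3,5-dimethoxyphenoxy)-3-phenylpropanoate | CCOC(=O)C[C@H](Oc1cc(OC)cc(OC)c1I)c1ccccc1
F6 | step 3 | (3S)-3-(2-iodo-3,5-dimethoxyphenoxy)-3-phenylpropanoic acid | OC(=O)C[C@H](Oc1cc(OC)cc(OC)c1I)c1ccccc1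
F7 | step 5 | 2-[(4S)-2,2-dimethyl-1,3-dioxolan-4-yl]propan-2-ol | CC1(C)OC[C@@H](C(C)(C)O)O1
F8 | step 5 | (2S)-3-methylbutane-1,2,3-triol | OC[C@H](O)C(C)(C)O
F9 | step 5 | (2S)-2,3-dihydroxy-3-methylbutyl 4-methylbenzenesulfonate | Cc1ccc(cc1)S(=O)(=O)OC[C@H](O)C(C)(C)O
F10 | step 5 | (S)-2-(oxiran-2-yl)propan-2-ol | CC(C)(O)[C@@H]1CO1
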